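The earlier runs and the new flask were computed with made-up constants; scatter was added.

In the first 10.0 min of Wednesday's run, which is the flask asked about, the left-handed product read 5 % and the right-handed product 0 %, with a scatter of 2 percentage points, so these early readings gave me no usable rate. I turned to Saturday's run, which carried 6 equiv of partner and ran to 50.0 min.

| flask | left-handed substrate | right-handed substrate | partner | racemization catalyst | added ligand | remark | time |
|---|---|---|---|---|---|---|---|
| Wednesday's | 0.46 M | 0.46 M | 3 equiv | 1 mol% | 16 mM | the very flask that is asked about, followed so far |  |
| Saturday's | 0.46 M | 0.46 M | 6 equiv | 1 mol% | 16 mM | run made earlier |  |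
| flask | 0.46 M | 0.46 M | 3.00 equiv | 1 mol% | 16 mM |  | 50 min |

| run | time / min | right-handed product / % | left-handed product / % | left-handed substrate / % | right-handed substrate / % |
|---|---|---|---|---|---|
| Wednesday's | 0.833 | 0 | 0 | 47 | 52 |
| Wednesday's | 1.33 | 3 | 0 | 48 | 48 |
| Wednesday's | 2.00 | 1 | 0 | 49 | 47 |
| Wednesday's | 4.00 | 0 | 0 | 51 | 49 |
| Wednesday's | 6.00 | 1 | 4 | 48 | 52 |
| Wednesday's | 10.0 | 0 | 5 | 50 | 47 |
| Saturday's | 8.00 | 3 | 3 | 46 | 49 |
| Saturday's | 15.0 | 6 | 12 | 45 | 48 |
| Saturday's | 25.0 | 2 | 14 | 35 | 47 |
| Saturday's | 30.0 | 7 | 14 | 39 | 45 |
| Saturday's | 40.0 | 7 | 17 | 32 | 43 |
| Saturday's | 50.0 | 8 | 19 | 29 | 43 |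

(standard deviation of a reading: 2 percentage points)

- partner is single-handed; left-handed substrate and right-handed substrate are mirror images of each other, charged as a racemate, each of them at the stated concentration
- the analysis behind the earlier runs scatters by 2 percentage points, standard deviation
- reactions considered so far: partner + left-handed substrate -> left-handed product; partner + right-handed substrate -> right-handed product; left-handed substrate + racemization catalyst <-> right-handed substrate + racemization catalyst; racemization catalyst + added ligand <-> idle complex
- the handed part of partner does not stay in what it makes, so the products of the two hands are mirror images too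

* the species that holds most of what was charged as left-handed substrate and right-handed substrate together, at 50 min (right-handed substrate / right-handed product / left-handed product / left-handed substrate)
* the largest share itself, whichever of these holds it, in percent of the left-handed substrate and right-handed substrate together charged

At the end of Saturday's run, the left-handed substrate read 29 % and the right-handed substrate 43 %. Substrate and product summed to 48.0 % for the left hand and 51.0 % for the right, so I let each hand run on its own. From the share charged and the share left, I read κ = 0.00109 /M/min, the right-hand constant: the first-order loss of right-handed substrate per molar of partner. The same reading for the left hand gave 0.00395 /M/min, a selectivity factor of 3.62.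

I assumed first order in partner, which these readings do not test. In Wednesday's flask, partner stood at 1.38 M, and I held it at that charge, a pseudo-first-order reckoning. My reckoning for 50 min gave 46.4 % of right-handed substrate, above 38.1 % of left-handed substrate. Those losses together would use 0.143 M of partner, 10.4 % of its charge, and on that low conversion over this time I let the reckoning stand.

The forecast named right-handed substrate at 46 %, with a range of 42 % to 49 %, and said: “Right-handed substrate holds most either way.”

The flask gave right-handed substrate at 44.9 %, above the left-handed substrate at 39.5 %.

    partner + left-handed substrate → left-handed product (k = 6.69 × 10⁻⁵ /M/s)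
    partner + right-handed substrate → right-handed product (k = 2.14 × 10⁻⁵ /M/s)
    left-handed substrate + racemization catalyst ⇌ right-handed substrate + racemization catalyst, rate k3*[racemization catalyst]*[left-handed substrate] forward; the back reaction follows from the equilibrium constant (k = 0.0431 /M/s)
    racemization catalyst + added ligand ⇌ idle complex (K = 74.0 /M, k = 0.0308 /M/s)

At 50 min, substrate and product summed to 48.9 % for the right hand and 51.1 % for the left. With κ, I reckoned 3.60 % of right-handed product in this flask, where it stood at 3.98 %. For the neighbour charged with 1.80 equiv of partner, κ gives 47.8 % of right-handed substrate, and that flask held 46.9 %.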